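**Retrosynthetic overview**
1. Locants: ring A is the benzene ring (C3a, C4, C5, C6, C7, C7a). Ring B is the five-membered enone ring (C1, C2, C3, C3a, C7a). Rings C and D are the five- and seven-membered azulene rings, with primed guaiazulene locants, joined to C2 through C3'.
2. Ring B is opened last by cutting C1–C7a and C3–C3a together. This leaves 1-(2-iodo-4-methylphenyl)-2-methylpropan-1-one (iodine on C3a) and the anhydride of 2-(guaiazulen-3-yl)but-2-enoic acid, which holds the whole C1–C2=C3 unit with rings C and D attached. In the forward direction, one palladium/norbornene ortho-acylation/ipso-Heck annulation joins the two C15 halves and gives the target directly.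
3. Enabling feature: in ring A, C3a lies between C4, which carries the isobutyryl group, and C7a, which is the only ortho C–H. The C4 acyl group blocks the second ortho site and, together with the new acyl group on C7a, drives out the norbornene. C1–C2=C3 is an enoyl unit whose C3 keeps one hydrogen for β-hydride elimination.
4. Acid fragment from guaiazulene: C2–C3' by uncatalysed acylation of nucleophilic C3' with oxalyl chloride, C2=C3 by Wittig ethylidenation. The aryl iodide comes from 2-iodo-4-methylbenzoic acid by acylation of an isopropyl Grignard reagent.
5. Ring order: rings A, C and D are bought. Ring B is the only ring formed, in the last step.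

Key step: step 6

Assumption: the target has no stereocentre and the C2–C3' axis is unspecified, so no stereocontrol is needed; "guaiazulen-3-yl" means 5-isopropyl-3,8-dimethylazulen-1-yl; the mediator 7-bromonorbornene is taken as an available auxiliary (from norbornene by bromination and dehydrobromination).

**Step 1**
Reactants: 1 2-iodo-4-methylbenzoic acid
Product: 3 1-(2-iodo-4-methylphenyl)-2-methylpropan-1-one, via 2-iodo-4-methylbenzoyl chloride 2 (not isolated)
Conditions: (COCl)2, cat. DMF, CH2Cl2, 0 °C to rt, evaporate; then iPrMgCl (slow addition), CuBr·SMe2 (5 mol %), THF, −78 °C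
Reagents that add atoms: isopropylmagnesium chloride, CC(C)[Mg]Cl; oxalyl chloride, O=C(Cl)C(=O)Cl (chlorine of intermediate 2 only)
Why: Acid chloride formation followed by copper-catalysed Grignard acylation, in which isopropyl transfer to the acyl chloride at −78 °C should outrun both iodine–magnesium exchange at the aryl iodide and addition to the hindered product ketone.

**Step 2**
Reactants: 4 guaiazulene (7-isopropyl-1,4-dimethylazulene)
Product: 6 methyl 2-(guaiazulen-3-yl)-2-oxoacetate, via guaiazulen-3-ylglyoxylyl chloride 5 (not isolated)
Conditions: 4 added to (COCl)2 (1.5 equiv), Et2O, −20 to 0 °C; then MeOH, 0 °C to rt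
Reagents that add atoms: oxalyl chloride, O=C(Cl)C(=O)Cl; methanol, CO
Why: Uncatalysed Friedel–Crafts acylation at C3', the only free nucleophilic position of ring C (C1' carries methyl), followed by methanolysis of the acyl chloride, with inverse addition into excess oxalyl chloride to suppress a second acylation.

**Step 3**
Reactants: 6 methyl 2-(guaiazulen-3-yl)-2-oxoacetate
Product: 7 methyl (E)-2-(guaiazulen-3-yl)but-2-enoate
Conditions: EtPPh3Br, KN(SiMe3)2, THF, 0 °C; then 6, −78 °C to rt
Reagents that add atoms: ethyltriphenylphosphonium bromide, CC[P+](c1ccccc1)(c1ccccc1)c1ccccc1.[Br-]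
Why: Wittig olefination, in which the nonstabilised ylide attacks the ester-activated keto carbonyl and the kinetic oxaphosphetane places the new methyl cis to the larger, twisted azulenyl group, so mainly the (E)-alkene is expected, a geometry that step 6 erases in any case.

**Step 4**
Reactants: 7 methyl (E)-2-(guaiazulen-3-yl)but-2-enoate
Product: 8 (E)-2-(guaiazulen-3-yl)but-2-enoic acid
Conditions: LiOH, THF/MeOH/H2O, 50 °C; then 1 M HCl to pH 4
Reagents that add atoms: lithium hydroxide, [Li+].[OH-]
Why: Saponification of a methyl ester by acyl–oxygen cleavage, under which the azulene and the trisubstituted alkene are inert.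

**Step 5**
Reactants: 8 (E)-2-(guaiazulen-3-yl)but-2-enoic acid (two molecules)
Product: 9 (E,E)-2-(guaiazulen-3-yl)but-2-enoic anhydride
Conditions: DCC (0.5 equiv), CH2Cl2, 0 °C to rt, filter
Reagents that add atoms: none
Why: Carbodiimide-mediated dehydration of a carboxylic acid to its symmetric anhydride under neutral conditions that leave the azulene and the alkene geometry untouched.

**Step 6**
Reactants: 3 1-(2-iodo-4-methylphenyl)-2-methylpropan-1-one; 9 (E,E)-2-(guaiazulen-3-yl)but-2-enoic anhydride
Product: 10 2-(guaiazulen-3-yl)-4-isobutyryl-3,7-dimethyl-1H-inden-1-one (CNP0225119.0)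
Conditions: 9 (1.5 equiv), Pd(OAc)2 (10 mol %), P(2-furyl)3 (25 mol %), 7-bromonorbornene (1 equiv), Cs2CO3 (3 equiv), 1,4-dioxane, 100 °C, argon, dark
Reagents that add atoms: none
Why: Zerovalent palladium inserts into the carbon–iodine bond at C3a of 3, the norbornene carbopalladates, and carbonate-assisted palladation of the only free ortho position (C7a–H) gives the aryl–norbornyl palladacycle; oxidative addition of an acyl C–O bond of 9 (tetravalent palladium) and reductive elimination then make C7a–C1, after which the two flanking groups (C4 isobutyryl, C7a enoyl) force β-carbon elimination of the norbornene and return the metal to C3a. The C3a–Pd bond adds to C3 of the now tethered enone to make C3–C3a, and the palladium enolate at C2 loses the C3 hydrogen by β-hydride elimination, which restores C2=C3 and, with Cs2CO3, zerovalent palladium. The closest known reaction type is the Catellani-type palladium/norbornene ortho-acylation/ipso-Heck annulation of ortho-substituted aryl iodides with α,β-unsaturated carboxylic anhydrides to indenones, which accepts α-aryl-β-substituted acyl donors. Ring B closes by a 5-endo-trig carbopalladation (a formal conjugate addition), workable because the palladium enolate can pass through its oxygen-bound form to reach a syn C3–H. No stereocentre remains, since the transient centres at C2 and C3 are erased by the elimination and both alkene isomers of 9 converge on 10. The step needs site selectivity (C4 is blocked and C7a–H is the single ortho C–H), acylation before Heck closure (strained norbornene inserts much faster than the hindered trisubstituted alkene of 9) and tolerance of the C7 methyl beside the reacting C–H (addressed with 7-bromonorbornene, a bridge-substituted mediator of the type used for aryl iodides substituted next to the reacting C–H), while the azulene is safe because its nucleophilic positions C1' and C3' are both substituted.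

**Compound list**
1 | 2-iodo-4-methylbenzoic acid | Cc1ccc(C(=O)O)c(I)c1 | starting material
2 | 2-iodo-4-methylbenzoyl chloride | Cc1ccc(C(=O)Cl)c(I)c1 | intermediate
3 | 1-(2-iodo-4-methylphenyl)-2-methylpropan-1-one | CC(C)C(=O)c1ccc(C)cc1I | intermediate
4 | guaiazulene | c1cc(C)c2cc(C(C)C)ccc(C)c1-2 | starting material
5 | guaiazulen-3-ylglyoxylyl chloride | O=C(Cl)C(=O)c1cc(C)c2cc(C(C)C)ccc(C)c1-2 | intermediate
6 | methyl 2-(guaiazulen-3-yl)-2-oxoacetate | COC(=O)C(=O)c1cc(C)c2cc(C(C)C)ccc(C)c1-2 | intermediate
7 | methyl (E)-2-(guaiazulen-3-yl)but-2-enoate | C/C=C(/C(=O)OC)c1cc(C)c2cc(C(C)C)ccc(C)c1-2 | intermediate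
8 | (E)-2-(guaiazulen-3-yl)but-2-enoic acid | C/C=C(/C(=O)O)c1cc(C)c2cc(C(C)C)ccc(C)c1-2 | intermediate
9 | (E,E)-2-(guaiazulen-3-yl)but-2-enoic anhydride | C/C=C(/C(=O)OC(=O)/C(=C/C)c1cc(C)c2cc(C(C)C)ccc(C)c1-2)c1cc(C)c2cc(C(C)C)ccc(C)c1-2 | intermediate
10 | 2-(guaiazulen-3-yl)-4-isobutyryl-3,7-dimethyl-1H-inden-1-one | CC1=C(c2cc(C)c3cc(C(C)C)ccc(C)c2-3)C(=O)c2c(C)ccc(C(=O)C(C)C)c21 | target

Total step count: 6. Longest linear sequence: 5 (steps 2 to 6, from guaiazulene). The acid 8 released in step 6 can be returned to step 5.

**Steps most likely to fail**

**Risk 1 (step 6).** Oxidative addition of the very bulky α-azulenyl acyl donor to a palladacycle already crowded by the C7 methyl may be outrun by norbornene-retaining reductive elimination or by premature ipso termination. The fallback sets out from 3 and 4 and returns at 10; it takes the azulene out of the annulation.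
- Compound 3 is annulated in the same palladium/norbornene manifold with small, commercial crotonic anhydride to give 4-isobutyryl-3,7-dimethyl-1H-inden-1-one F1.
- Br2 in CH2Cl2 at 0 °C adds across C2=C3 to give racemic trans-2,3-dibromo-4-isobutyryl-3,7-dimethylindan-1-one F2.
- Et3N removes hydrogen bromide from it to give 2-bromo-4-isobutyryl-3,7-dimethyl-1H-inden-1-one F3.
- The C2–C3' bond is then made by direct C3'–H coupling of guaiazulene 4 with F3 (Pd(OAc)2, KOAc, DMAc, 120 °C), which should give 10.

**Risk 2 (step 3).** The basic ylide may deprotonate the acidified C4' methyl group of the 3'-acylazulene, and attack on a keto group that is both hindered by this peri methyl and deactivated by azulene donation may be slow. The fallback sets out from 6 and returns at 7; it replaces olefination by addition and elimination.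
- EtMgBr in THF at −78 °C adds to the keto carbonyl to give racemic methyl 2-(guaiazulen-3-yl)-2-hydroxybutanoate F4.
- Catalytic TsOH in toluene ionises F4 to the azulene-stabilised cation, which loses a proton and should give the thermodynamic (E)-ester 7.

**Risk 3 (step 1).** Iodine–magnesium exchange at the activated ortho carbon–iodine bond may compete with acyl transfer, and the Grignard reagent may reduce or add to the ketone. The fallback sets out from 2 and returns at 3; it avoids organomagnesium reagents altogether.
- C-acylation of methyl isobutyrate (LiN(iPr)2, THF, −78 °C) with 2 gives methyl 3-(2-iodo-4-methylphenyl)-2,2-dimethyl-3-oxopropanoate F5.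
- Krapcho dealkoxycarbonylation (LiCl, wet DMSO, 150 °C) then leaves the isopropyl ketone 3.

**Further compounds**
F1 | step 6 | 4-isobutyryl-3,7-dimethyl-1H-inden-1-one | CC1=CC(=O)c2c(C)ccc(C(=O)C(C)C)c21
F2 | step 6 | trans-2,3-dibromo-4-isobutyryl-3,7-dimethylindan-1-one (racemic, one enantiomer drawn) | O=C1[C@@H](Br)[C@](C)(Br)c2c(C(=O)C(C)C)ccc(C)c21
F3 | step 6 | 2-bromo-4-isobutyryl-3,7-dimethyl-1H-inden-1-one | CC1=C(Br)C(=O)c2c(C)ccc(C(=O)C(C)C)c21
F4 | step 3 | methyl 2-(guaiazulen-3-yl)-2-hydroxybutanoate (racemic) | CCC(O)(C(=O)OC)c1cc(C)c2cc(C(C)C)ccc(C)c1-2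
F5 | step 1 | methyl 3-(2-iodo-4-methylphenyl)-2,2-dimethyl-3-oxopropanoate | COC(=O)C(C)(C)C(=O)c1ccc(C)cc1I
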